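**Retrosynthetic overview** (terpenoid numbering: ring A = C1–C5 + C10, ring B = C5–C10, C11 = benzylic CH2)

1. The hydroxy-methoxy-quinone is carried as a 2,3,5,6-tetramethoxyphenyl group and unmasked last with (NH4)2Ce(NO3)6, followed by selective hydrolysis of one vinylogous ester.
2. The feature used: in ring A the fusion bond C5–C10 and the bond C3–C4 to the gem-dimethyl carbon flank C4–C5. Ring A is therefore the cyclohexene of a [4+2] between diene C10=C1–C2(OSi)=C3 and the enone double bond C5=C4(CH3)2, and the chain C6–C7–C8–C9 is the tether that becomes ring B.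
3. Rings A and B are closed together from acyclic trienone 24. The C6 carbonyl is then turned into the C5=C6 alkene by reduction and anti elimination (enolization of the C6 ketone toward C5 would place the oxygen against the C4 methyls, so an enolate-based route is not relied on), and the C2 oxygen is removed.
4. Trienone 24 comes from Weinreb amide 21. The silyloxydiene is made while C6 is still an amide, so only one ketone can be enolized; the β,β-dimethyl enone is added last with an alkenyl Grignard reagent.
5. C8 and C9 are set on (S)-4-methyl-δ-valerolactone by methylation, then benzylation anti to the C4 methyl. A reduction/oxidative lactonization moves the carbonyl from C10 to C6.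

Key step: step 14

Remark: methyl hydrogen (R)-3-methylglutarate (6) is assumed to be a commercial, enantiopure starting material; "β" means the face of ring B that carries the 8- and 9-methyl groups, so 9-CH2Ar and 10-H are α.

**Route**

Step 1
Reactants: 1 1,2,4,5-tetramethoxybenzene
Product: 3 2,3,5,6-tetramethoxybenzaldehyde, via aryllithium 2 (not isolated)
Conditions: n-BuLi, TMEDA, THF, 0 °C; DMF, 0 °C to rt; aq. HCl
Reagents that add atoms: N,N-dimethylformamide, CN(C)C=O
Why: Directed ortho-lithiation at the ring CH flanked by two methoxy groups, followed by formylation of the aryllithium with DMF, is standard for this arene.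

Step 2
Reactants: 3 2,3,5,6-tetramethoxybenzaldehyde
Product: 4 (2,3,5,6-tetramethoxyphenyl)methanol
Conditions: NaBH4, MeOH, 0 °C
Reagents that add atoms: none
Why: Borohydride reduction of an aromatic aldehyde to the benzylic alcohol, with no other reducible group present.

Step 3
Reactants: 4 (2,3,5,6-tetramethoxyphenyl)methanol
Product: 5 3-(bromomethyl)-1,2,4,5-tetramethoxybenzene
Conditions: PBr3, Et2O, 0 °C
Reagents that add atoms: phosphorus tribromide, BrP(Br)Br
Why: PBr3 converts the electron-rich benzylic alcohol into the bromide by SN2 displacement of the phosphite ester, and the aryl ethers tolerate the short cold treatment.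

Step 4
Reactants: 6 (R)-5-methoxy-3-methyl-5-oxopentanoic acid
Product: 8 (S)-4-methyloxan-2-one, via hydroxy acid 7 (not isolated)
Conditions: LiBH4, THF, 0 to 40 °C; then 3 M HCl, rt
Reagents that add atoms: none
Why: LiBH4 reduces the methyl ester but not the lithium carboxylate formed in situ, and the δ-hydroxy acid lactonizes on acidification; the stereocentre is untouched (the descriptor changes from R to S only because the CIP priorities change).

Step 5
Reactants: 8 (S)-4-methyloxan-2-one
Product: 10 (3R,4S)-3,4-dimethyloxan-2-one, via lithium enolate 9 (not isolated)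
Conditions: LiN(i-Pr)2, THF, −78 °C; MeI, −78 to −40 °C
Reagents that add atoms: iodomethane, CI
Why: Kinetic enolate alkylation of a δ-lactone, the electrophile entering anti to the C4 methyl to give the trans product; this new centre is planarized again in step 6, so its configuration is not critical.

Step 6
Reactants: 10 (3R,4S)-3,4-dimethyloxan-2-one; 5 3-(bromomethyl)-1,2,4,5-tetramethoxybenzene
Product: 12 (3R,4S)-3,4-dimethyl-3-[(2,3,5,6-tetramethoxyphenyl)methyl]oxan-2-one, via lithium enolate 11 (not isolated)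
Conditions: LiN(i-Pr)2, THF, DMPU, −78 °C; 5, −78 to −20 °C
Reagents that add atoms: none
Why: SN2 alkylation of the trisubstituted lactone enolate with a benzylic bromide; allylic 1,2-strain with the enolate methyl turns the C4 methyl pseudo-axial, so the benzyl group enters on the opposite face and the quaternary C9 is set with its methyl cis to the C8 methyl.

Step 7
Reactants: 12 (3R,4S)-3,4-dimethyl-3-[(2,3,5,6-tetramethoxyphenyl)methyl]oxan-2-one
Product: 13 (2R,3S)-2,3-dimethyl-2-[(2,3,5,6-tetramethoxyphenyl)methyl]pentane-1,5-diol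
Conditions: LiAlH4, THF, 0 °C to rt
Reagents that add atoms: none
Why: LiAlH4 reduction of a lactone to the 1,5-diol, with no stereocentre at risk.

Step 8
Reactants: 13 (2R,3S)-2,3-dimethyl-2-[(2,3,5,6-tetramethoxyphenyl)methyl]pentane-1,5-diol
Product: 15 (4S,5R)-4,5-dimethyl-5-[(2,3,5,6-tetramethoxyphenyl)methyl]oxan-2-one, via lactol 14 (not isolated)
Conditions: (n-Pr4N)RuO4 (5 mol %), N-methylmorpholine N-oxide, 4 Å MS, CH2Cl2, rt
Reagents that add atoms: none
Why: Ley–Griffith oxidative lactonization: the unhindered C6 carbinol is oxidized in preference to the neopentyl C10 carbinol, the hydroxy aldehyde closes to the lactol and this is oxidized on, which moves the carbonyl from C10 to C6.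

Step 9
Reactants: 15 (4S,5R)-4,5-dimethyl-5-[(2,3,5,6-tetramethoxyphenyl)methyl]oxan-2-one
Product: 16 (3S,4R)-5-hydroxy-N-methoxy-N,3,4-trimethyl-4-[(2,3,5,6-tetramethoxyphenyl)methyl]pentanamide
Conditions: MeNH(OMe)·HCl, i-PrMgCl, THF, −20 to 0 °C
Reagents that add atoms: N,O-dimethylhydroxylamine hydrochloride, CNOC.Cl
Why: Weinreb aminolysis of the unhindered lactone carbonyl by the chloromagnesium amide frees the neopentyl alcohol and installs the amide that later becomes the C6 ketone.

Step 10
Reactants: 16 (3S,4R)-5-hydroxy-N-methoxy-N,3,4-trimethyl-4-[(2,3,5,6-tetramethoxyphenyl)methyl]pentanamide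
Product: 17 (3S,4R)-N-methoxy-N,3,4-trimethyl-5-oxo-4-[(2,3,5,6-tetramethoxyphenyl)methyl]pentanamide
Conditions: Dess–Martin periodinane, NaHCO3, CH2Cl2, 0 °C to rt
Reagents that add atoms: none
Why: Dess–Martin oxidation of the neopentyl primary alcohol to an aldehyde on a quaternary carbon, which cannot epimerize; used at once to avoid relactonization of 16.

Step 11
Reactants: 17 (3S,4R)-N-methoxy-N,3,4-trimethyl-5-oxo-4-[(2,3,5,6-tetramethoxyphenyl)methyl]pentanamide; 18 dimethyl (2-oxopropyl)phosphonate
Product: 20 (3S,4R,5E)-N-methoxy-N,3,4-trimethyl-7-oxo-4-[(2,3,5,6-tetramethoxyphenyl)methyl]oct-5-enamide, via sodium phosphonate salt 19 (not isolated)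
Conditions: 18, NaH, THF, 0 °C; then 17, 0 to 40 °C
Reagents that add atoms: none
Why: Horner–Wadsworth–Emmons olefination of the hindered, non-enolizable aldehyde with the stabilized ketophosphonate anion should give the (E)-enone.

Step 12
Reactants: 20 (3S,4R,5E)-N-methoxy-N,3,4-trimethyl-7-oxo-4-[(2,3,5,6-tetramethoxyphenyl)methyl]oct-5-enamide
Product: 21 (3S,4R,5E)-7-[(tert-butyldimethylsilyl)oxy]-N-methoxy-N,3,4-trimethyl-4-[(2,3,5,6-tetramethoxyphenyl)methyl]octa-5,7-dienamide
Conditions: TBSOTf, Et3N, CH2Cl2, −78 to 0 °C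
Reagents that add atoms: tert-butyldimethylsilyl trifluoromethanesulfonate, CC(C)(C)[Si](C)(C)OS(=O)(=O)C(F)(F)F
Why: Soft enolization of the methyl enone on its methyl group gives the 2-silyloxy-1,3-diene; the Weinreb amide is far less acidic and is not enolized, which is why the second ketone is still masked here.

Step 13
Reactants: 21 (3S,4R,5E)-7-[(tert-butyldimethylsilyl)oxy]-N-methoxy-N,3,4-trimethyl-4-[(2,3,5,6-tetramethoxyphenyl)methyl]octa-5,7-dienamide; 22 2-methylprop-1-enylmagnesium bromide
Product: 24 (6S,7R,8E)-10-[(tert-butyldimethylsilyl)oxy]-2,6,7-trimethyl-7-[(2,3,5,6-tetramethoxyphenyl)methyl]undeca-2,8,10-trien-4-one, via tetrahedral magnesium adduct 23 (not isolated)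
Conditions: 22, THF, 0 °C; cold aq. NH4Cl
Reagents that add atoms: none
Why: Weinreb ketone synthesis: the alkenyl Grignard addition stops at the chelated adduct, which releases the β,β-dimethyl enone only on mild aqueous work-up, and the TBS dienol ether is inert to both.

Step 14
Reactants: 24 (6S,7R,8E)-10-[(tert-butyldimethylsilyl)oxy]-2,6,7-trimethyl-7-[(2,3,5,6-tetramethoxyphenyl)methyl]undeca-2,8,10-trien-4-one
Product: 25 (5βH,10αH)-2-(tert-butyldimethylsilyloxy)-4,4,8β,9β-tetramethyl-9α-(2,3,5,6-tetramethoxybenzyl)decal-1-en-6-one (trans-fused)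
Conditions: toluene (0.01 M), BHT (cat.), Et3N (cat.), sealed tube, 190 °C
Reagents that add atoms: none
Why: A thermal, concerted but asynchronous normal-demand [4+2] cycloaddition in which the diene C10=C1–C2(OTBS)=C3 adds across C5=C4, the nucleophilic terminus C3 bonding to the enone β-carbon C4 and C10 to C5; the closest known reaction type is the intramolecular Diels–Alder reaction of 2-silyloxy-1,3-dienes with tethered enones (1,7,9-decatrien-3-ones). Ring A is closed as the new cyclohexene of the cycloaddition, and ring B is closed by the C5–C10 bond through the four-atom tether C6–C7–C8–C9 in a chair-like six-membered array. C10 is controlled by C8 and C9: in the chair the C8 methyl and the C9 CH2Ar group are equatorial and the C9 methyl axial, so C5 adds to the diene face that leaves H-10 cis to CH2Ar. C5 is set by the exo orientation of the C6 carbonyl (trans fusion), because the endo mode would push C4 and its two methyls under the axial C9 methyl; this centre is removed in step 16 and a cis-fused epimer would equilibrate to 25 through the enol. The step needs reactivity from a β,β-dimethylated dienophile and facial selectivity at C10: the first is served by the silyloxy donor, the conjugated C6 carbonyl and the Thorpe–Ingold effect of quaternary C9, the second by the equatorial preference of the C8 methyl, and the regiochemistry is fixed by the tether.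

Step 15
Reactants: 25 (5βH,10αH)-2-(tert-butyldimethylsilyloxy)-4,4,8β,9β-tetramethyl-9α-(2,3,5,6-tetramethoxybenzyl)decal-1-en-6-one
Product: 26 (5βH,10αH)-2-(tert-butyldimethylsilyloxy)-4,4,8β,9β-tetramethyl-9α-(2,3,5,6-tetramethoxybenzyl)decal-1-en-6α-ol (axial OH)
Conditions: LiBH(s-Bu)3, THF, −78 to 0 °C; H2O
Reagents that add atoms: none
Why: The bulky hydride attacks the C6 ketone from the equatorial direction, away from the syn-axial 4α-methyl, to give the axial 6α-alcohol that is anti-periplanar to H-5; the silyl enol ether is inert to hydride.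

Step 16
Reactants: 26 the axial 6α-alcohol
Product: 28 (10αH)-2-(tert-butyldimethylsilyloxy)-4,4,8β,9β-tetramethyl-9α-(2,3,5,6-tetramethoxybenzyl)decalin-1,5-diene, via dichlorophosphate 27 (not isolated)
Conditions: POCl3, pyridine, 0 to 70 °C
Reagents that add atoms: none
Why: E2 dehydration through the dichlorophosphate: the axial leaving group is anti-periplanar to axial H-5, and loss of H-5 gives the more substituted (Zaitsev) C5=C6 alkene and relieves the 1,3-diaxial strain with the 4α-methyl, as in the dehydration of axial 6-hydroxy steroids to 5-enes; the C5 stereocentre disappears here.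

Step 17
Reactants: 28 the 1,5-diene silyl enol ether
Product: 29 (10αH)-4,4,8β,9β-tetramethyl-9α-(2,3,5,6-tetramethoxybenzyl)decal-5-en-2-one
Conditions: 1 M HCl (cat.), THF/H2O, 0 °C to rt
Reagents that add atoms: none
Why: Mild acid hydrolysis of the silyl enol ether gives the C2 ketone; the alkene is separated from the carbonyl by sp3 C10, so neither conjugation nor epimerization at C10 is expected.

Step 18
Reactants: 29 (10αH)-4,4,8β,9β-tetramethyl-9α-(2,3,5,6-tetramethoxybenzyl)decal-5-en-2-one
Product: 31 3-{[(1R,2S,8aS)-1,2,5,5-tetramethyl-1,2,3,5,6,7,8,8a-octahydronaphthalen-1-yl]methyl}-1,2,4,5-tetramethoxybenzene, via hydrazone 30 (not isolated)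
Conditions: N2H4·H2O, KOH, diethylene glycol, 130 °C then 195 °C
Reagents that add atoms: none
Why: Wolff–Kishner reduction (Huang–Minlon procedure) removes the C2 carbonyl through the hydrazone; the isolated trisubstituted alkene and the unactivated aryl ethers should survive the base.

Step 19
Reactants: 31 the tetramethoxyarene
Product: 32 2,5-dimethoxy-3-{[(1R,2S,8aS)-1,2,5,5-tetramethyl-1,2,3,5,6,7,8,8a-octahydronaphthalen-1-yl]methyl}cyclohexa-2,5-diene-1,4-dione
Conditions: (NH4)2Ce(NO3)6, MeCN/H2O, 0 °C
Reagents that add atoms: water, O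
Why: Oxidative demethylation of a para-dimethoxy pair gives the 2,5-dimethoxy-1,4-benzoquinone (both para pairs lead to the same quinone), and the hindered alkene is oxidized far more slowly than the arene.

Step 20
Reactants: 32 the dimethoxyquinone
Product: 33 2-hydroxy-5-methoxy-3-{[(1R,2S,8aS)-1,2,5,5-tetramethyl-1,2,3,5,6,7,8,8a-octahydronaphthalen-1-yl]methyl}cyclohexa-2,5-diene-1,4-dione (CNP0348245.1)
Conditions: KOH, MeOH/H2O, rt; then 1 M HCl
Reagents that add atoms: potassium hydroxide, [K+].[OH-]
Why: Addition–elimination of hydroxide on the vinylogous ester; by analogy with other 3-alkyl-2,5-dimethoxy-1,4-benzoquinones the methoxy group next to the alkyl substituent should be the one exchanged, and acidification gives the hydroxyquinone.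

**Compound list**

1 | 1,2,4,5-tetramethoxybenzene | COc1cc(OC)c(OC)cc1OC | starting material
2 | (2,3,5,6-tetramethoxyphenyl)lithium | [Li]c1c(OC)c(OC)cc(OC)c1OC | intermediate
3 | 2,3,5,6-tetramethoxybenzaldehyde | O=Cc1c(OC)c(OC)cc(OC)c1OC | intermediate
4 | (2,3,5,6-tetramethoxyphenyl)methanol | OCc1c(OC)c(OC)cc(OC)c1OC | intermediate
5 | 3-(bromomethyl)-1,2,4,5-tetramethoxybenzene | BrCc1c(OC)c(OC)cc(OC)c1OC | intermediate
6 | (R)-5-methoxy-3-methyl-5-oxopentanoic acid (methyl hydrogen (R)-3-methylglutarate) | COC(=O)C[C@H](C)CC(=O)O | starting material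
7 | (S)-5-hydroxy-3-methylpentanoic acid | OCC[C@H](C)CC(=O)O | intermediate
8 | (S)-4-methyloxan-2-one | O=C1C[C@@H](C)CCO1 | intermediate
9 | lithium enolate of 8 | C[C@H]1CCOC(O[Li])=C1 | intermediate
10 | (3R,4S)-3,4-dimethyloxan-2-one | C[C@H]1CCOC(=O)[C@@H]1C | intermediate
11 | lithium enolate of 10 | C[C@H]1CCOC(O[Li])=C1C | intermediate
12 | (3R,4S)-3,4-dimethyl-3-[(2,3,5,6-tetramethoxyphenyl)methyl]oxan-2-one | C[C@H]1CCOC(=O)[C@]1(C)Cc1c(OC)c(OC)cc(OC)c1OC | intermediate
13 | (2R,3S)-2,3-dimethyl-2-[(2,3,5,6-tetramethoxyphenyl)methyl]pentane-1,5-diol | OC[C@](C)(Cc1c(OC)c(OC)cc(OC)c1OC)[C@@H](C)CCO | intermediate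
14 | (4S,5R)-4,5-dimethyl-5-[(2,3,5,6-tetramethoxyphenyl)methyl]oxan-2-ol (lactol) | OC1C[C@H](C)[C@@](C)(Cc2c(OC)c(OC)cc(OC)c2OC)CO1 | intermediate
15 | (4S,5R)-4,5-dimethyl-5-[(2,3,5,6-tetramethoxyphenyl)methyl]oxan-2-one | O=C1C[C@H](C)[C@@](C)(Cc2c(OC)c(OC)cc(OC)c2OC)CO1 | intermediate
16 | (3S,4R)-5-hydroxy-N-methoxy-N,3,4-trimethyl-4-[(2,3,5,6-tetramethoxyphenyl)methyl]pentanamide | CON(C)C(=O)C[C@H](C)[C@@](C)(Cc1c(OC)c(OC)cc(OC)c1OC)CO | intermediate
17 | (3S,4R)-N-methoxy-N,3,4-trimethyl-5-oxo-4-[(2,3,5,6-tetramethoxyphenyl)methyl]pentanamide | CON(C)C(=O)C[C@H](C)[C@@](C)(Cc1c(OC)c(OC)cc(OC)c1OC)C=O | intermediate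
18 | dimethyl (2-oxopropyl)phosphonate | COP(=O)(CC(C)=O)OC | starting material
19 | sodium salt of 18 | [Na+].COP(=O)(OC)[CH-]C(C)=O | intermediate
20 | (3S,4R,5E)-N-methoxy-N,3,4-trimethyl-7-oxo-4-[(2,3,5,6-tetramethoxyphenyl)methyl]oct-5-enamide | CON(C)C(=O)C[C@H](C)[C@@](C)(Cc1c(OC)c(OC)cc(OC)c1OC)/C=C/C(C)=O | intermediate
21 | (3S,4R,5E)-7-[(tert-butyldimethylsilyl)oxy]-N-methoxy-N,3,4-trimethyl-4-[(2,3,5,6-tetramethoxyphenyl)methyl]octa-5,7-dienamide | CON(C)C(=O)C[C@H](C)[C@@](C)(Cc1c(OC)c(OC)cc(OC)c1OC)/C=C/C(=C)O[Si](C)(C)C(C)(C)C | intermediate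
22 | 2-methylprop-1-enylmagnesium bromide | CC(C)=C[Mg]Br | starting material
23 | tetrahedral magnesium adduct of 21 and 22 | CON(C)C(O[Mg]Br)(C=C(C)C)C[C@H](C)[C@@](C)(Cc1c(OC)c(OC)cc(OC)c1OC)/C=C/C(=C)O[Si](C)(C)C(C)(C)C | intermediate
24 | (6S,7R,8E)-10-[(tert-butyldimethylsilyl)oxy]-2,6,7-trimethyl-7-[(2,3,5,6-tetramethoxyphenyl)methyl]undeca-2,8,10-trien-4-one | COc1cc(OC)c(OC)c(C[C@@](C)(/C=C/C(=C)O[Si](C)(C)C(C)(C)C)[C@@H](C)CC(=O)C=C(C)C)c1OC | intermediate
25 | (5βH,10αH)-2-(tert-butyldimethylsilyloxy)-4,4,8β,9β-tetramethyl-9α-(2,3,5,6-tetramethoxybenzyl)decal-1-en-6-one (trans-fused) | COc1cc(OC)c(OC)c(C[C@@]2(C)[C@@H]3C=C(O[Si](C)(C)C(C)(C)C)CC(C)(C)[C@H]3C(=O)C[C@@H]2C)c1OC | intermediate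
26 | 6α-alcohol of 25 (axial OH) | COc1cc(OC)c(OC)c(C[C@@]2(C)[C@@H]3C=C(O[Si](C)(C)C(C)(C)C)CC(C)(C)[C@H]3[C@@H](O)C[C@@H]2C)c1OC | intermediate
27 | 6α-dichlorophosphate of 26 | COc1cc(OC)c(OC)c(C[C@@]2(C)[C@@H]3C=C(O[Si](C)(C)C(C)(C)C)CC(C)(C)[C@H]3[C@@H](OP(=O)(Cl)Cl)C[C@@H]2C)c1OC | intermediate
28 | (10αH)-2-(tert-butyldimethylsilyloxy)-4,4,8β,9β-tetramethyl-9α-(2,3,5,6-tetramethoxybenzyl)decalin-1,5-diene | COc1cc(OC)c(OC)c(C[C@@]2(C)[C@@H]3C=C(O[Si](C)(C)C(C)(C)C)CC(C)(C)C3=CC[C@@H]2C)c1OC | intermediate
29 | (10αH)-4,4,8β,9β-tetramethyl-9α-(2,3,5,6-tetramethoxybenzyl)decal-5-en-2-one | COc1cc(OC)c(OC)c(C[C@@]2(C)[C@@H]3CC(=O)CC(C)(C)C3=CC[C@@H]2C)c1OC | intermediate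
30 | hydrazone of 29 | COc1cc(OC)c(OC)c(C[C@@]2(C)[C@@H]3CC(=NN)CC(C)(C)C3=CC[C@@H]2C)c1OC | intermediate
31 | 3-{[(1R,2S,8aS)-1,2,5,5-tetramethyl-1,2,3,5,6,7,8,8a-octahydronaphthalen-1-yl]methyl}-1,2,4,5-tetramethoxybenzene | COc1cc(OC)c(OC)c(C[C@@]2(C)[C@@H]3CCCC(C)(C)C3=CC[C@@H]2C)c1OC | intermediate
32 | 2,5-dimethoxy-3-{[(1R,2S,8aS)-1,2,5,5-tetramethyl-1,2,3,5,6,7,8,8a-octahydronaphthalen-1-yl]methyl}cyclohexa-2,5-diene-1,4-dione | COC1=CC(=O)C(OC)=C(C[C@@]2(C)[C@@H]3CCCC(C)(C)C3=CC[C@@H]2C)C1=O | intermediate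
33 | 2-hydroxy-5-methoxy-3-{[(1R,2S,8aS)-1,2,5,5-tetramethyl-1,2,3,5,6,7,8,8a-octahydronaphthalen-1-yl]methyl}cyclohexa-2,5-diene-1,4-dione (CNP0348245.1) | COC1=CC(=O)C(O)=C(C[C@@]2(C)[C@@H]3CCCC(C)(C)C3=CC[C@@H]2C)C1=O | target

**Step count**

Total: 20 steps. Longest linear sequence: 18 steps (steps 1 to 3 and then 6 to 20, from 1); the lactone branch (steps 4 and 5, from 6) joins at step 6.

**Steps most likely to fail**

1. Step 14. The cycloaddition may be too slow at temperatures the silyl dienol ether tolerates, because the new bond to C4 creates a quaternary carbon from a β,β-dimethylated dienophile; the preference for the desired C10 face may also be modest. The fallback sets out from 21 and comes back at 25. Prop-1-ynylmagnesium bromide (THF, 0 °C) should convert the Weinreb amide into (6S,7R,8E)-10-[(tert-butyldimethylsilyl)oxy]-6,7-dimethyl-7-[(2,3,5,6-tetramethoxyphenyl)methyl]undeca-8,10-dien-2-yn-4-one F1. The alkynone is a less hindered and more reactive dienophile, so the same intramolecular cycloaddition through the same chair tether should proceed at 110–140 °C in toluene and give the cyclohexa-1,4-diene that keeps the conjugated C4=C5–C6=O unit, dienone F2. Conjugate addition of Me2CuLi (Et2O, −20 °C) to this exocyclic tetrasubstituted enone, a pulegone-type acceptor, places the second methyl on C4, and protonation of the resulting C5 enolate (aq. NH4Cl) gives 25.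

2. Step 16. The elimination may remove the axial proton at C7 instead of H-5 and give the C6=C7 isomer, or chloride may substitute at C6. The fallback sets out from 25 and comes back at 28. The ketone is deprotonated under equilibrating conditions (KN(SiMe3)2, slightly less than one equivalent, THF, −78 to 0 °C) and the enolate is trapped with PhNTf2 as the C5=C6 enol triflate F3. Reduction with Pd(OAc)2, PPh3, Bu3N and HCO2H in DMF at 60 °C then gives 28. Because the C5 enolate is strained against the C4 methyls, the equilibrium may not favour it; in that case the same enolate is available regiospecifically from the cuprate addition to F2 described under point 1 and can be trapped with PhNTf2 directly.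

3. Step 6. Formation of the quaternary centre with a di-ortho-substituted benzylic bromide may stall, with O-alkylation or decomposition of the bromide competing. The fallback sets out from 10 and comes back at 12. The enolate 11 is added to aldehyde 3 (THF, −78 °C), a carbonyl addition that is sterically less demanding than the SN2 reaction and should take place on the same face, to give the β-hydroxy lactone F4. Ionic deoxygenation of the benzylic alcohol (Et3SiH, CF3CO2H, CH2Cl2, 0 °C) then gives 12; the cation is stabilized by the methoxy groups and has no β-hydrogen on the quaternary carbon to lose.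

**Further compounds**

F1 | step 14 | (6S,7R,8E)-10-[(tert-butyldimethylsilyl)oxy]-6,7-dimethyl-7-[(2,3,5,6-tetramethoxyphenyl)methyl]undeca-8,10-dien-2-yn-4-one | COc1cc(OC)c(OC)c(C[C@@](C)(/C=C/C(=C)O[Si](C)(C)C(C)(C)C)[C@@H](C)CC(=O)C#CC)c1OC
F2 | step 14 | (10αH)-2-(tert-butyldimethylsilyloxy)-4,8β,9β-trimethyl-9α-(2,3,5,6-tetramethoxybenzyl)decalin-1,4-dien-6-one | COc1cc(OC)c(OC)c(C[C@@]2(C)[C@@H]3C=C(O[Si](C)(C)C(C)(C)C)CC(C)=C3C(=O)C[C@@H]2C)c1OC
F3 | step 16 | (10αH)-2-(tert-butyldimethylsilyloxy)-4,4,8β,9β-tetramethyl-9α-(2,3,5,6-tetramethoxybenzyl)decalin-1,5-dien-6-yl trifluoromethanesulfonate | COc1cc(OC)c(OC)c(C[C@@]2(C)[C@@H]3C=C(O[Si](C)(C)C(C)(C)C)CC(C)(C)C3=C(OS(=O)(=O)C(F)(F)F)C[C@@H]2C)c1OC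
F4 | step 6 | (3S,4S)-3-[hydroxy(2,3,5,6-tetramethoxyphenyl)methyl]-3,4-dimethyloxan-2-one | C[C@H]1CCOC(=O)[C@]1(C)C(O)c1c(OC)c(OC)cc(OC)c1OC
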